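**Plan**

- Retrosynthesis: after unmasking N4 (Boc) and the four phenols (MOM), the two aryl–Cβ bonds are cut first, then the two amide C–N bonds at N1 and N8.
- Enabling feature: in each arm, ring carbon C1 of a 3,4-dioxygenated benzene ring (para to one oxygen, meta to the other) sits on the β-carbon of an E-configured N-alkyl acrylamide. This Ar–CH=CH–C(=O)NH unit is what a Heck arylation of a terminal acrylamide delivers directly.
- Forward: spermidine is differentiated (N1/N8 trifluoroacetamides, N4-Boc, trifluoroacetamides removed) and acryloylated at both primary nitrogens. The open chain is then capped at both ends in one twofold Mizoroki–Heck coupling with MOM-protected 4-bromocatechol, and a single acidic step removes all five protecting groups.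
- Rings: none is formed; both benzene rings come from 4-bromocatechol.
- Stereochemistry: there are no stereocentres; both E double bonds are set in the Heck step by syn carbopalladation and syn β-hydride elimination and are not touched afterwards.

Key step: step 5

Assumption: the target is drawn as the free base; the last step would deliver it as its N4 hydrochloride, which is treated as the same compound 13 and written in neutral form. The salt is the form to store, since the protonated amine cannot add to the cinnamamide and the catechols are less prone to air oxidation.

**Step 1**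
Reactants: 1 spermidine; 2 ethyl trifluoroacetate; 3 di-tert-butyl dicarbonate
Product: 5 tert-butyl N-[3-(trifluoroacetamido)propyl]-N-[4-(trifluoroacetamido)butyl]carbamate, via N1,N8-bis(trifluoroacetyl)spermidine 4 (not isolated)
Conditions: 2 (2.1 equiv), MeOH, −78 °C to 0 °C; then 3 (1.5 equiv), 0 °C to rt
Reagents that add atoms: ethyl trifluoroacetate (2), CCOC(=O)C(F)(F)F; di-tert-butyl dicarbonate (3), CC(C)(C)OC(=O)OC(=O)OC(C)(C)C
Why: Ethyl trifluoroacetate acylates the two unhindered primary amines far faster than the secondary N4 (chemoselective ester aminolysis), and the remaining secondary amine then takes up Boc2O in the same flask (carbamate formation).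

**Step 2**
Reactants: 5 tert-butyl N-[3-(trifluoroacetamido)propyl]-N-[4-(trifluoroacetamido)butyl]carbamate
Product: 6 tert-butyl N-(4-aminobutyl)-N-(3-aminopropyl)carbamate (N4-Boc-spermidine)
Conditions: K2CO3 (5 equiv), MeOH/H2O (5:1), rt to 50 °C
Reagents that add atoms: none
Why: Trifluoroacetamides are cleaved by mild carbonate-mediated hydrolysis, conditions under which the tert-butyl carbamate is inert.

**Step 3**
Reactants: 6 tert-butyl N-(4-aminobutyl)-N-(3-aminopropyl)carbamate; 7 acryloyl chloride
Product: 8 tert-butyl N-(3-acrylamidopropyl)-N-(4-acrylamidobutyl)carbamate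
Conditions: 7 (2.2 equiv), Et3N (3 equiv), BHT (trace), CH2Cl2, −20 °C to 0 °C
Reagents that add atoms: acryloyl chloride (7), C=CC(=O)Cl
Why: N-Acylation of primary amines by an acid chloride (Schotten–Baumann-type amide formation) is much faster at low temperature than aza-Michael addition to the acrylamide being formed, and N4 is blocked as its carbamate.

**Step 4**
Reactants: 9 4-bromocatechol; 10 chloromethyl methyl ether
Product: 11 4-bromo-1,2-bis(methoxymethoxy)benzene
Conditions: 10 (2.6 equiv), i-Pr2NEt (3.5 equiv), CH2Cl2, 0 °C to rt, Ar
Reagents that add atoms: chloromethyl methyl ether (10), COCCl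
Why: Base-mediated O-alkylation of both phenols by the highly electrophilic chloromethyl ether (Williamson-type formation of the acetal ethers) is standard for catechols and leaves the aryl bromide untouched.

**Step 5**
Reactants: 8 tert-butyl N-(3-acrylamidopropyl)-N-(4-acrylamidobutyl)carbamate; 11 4-bromo-1,2-bis(methoxymethoxy)benzene
Product: 12 tert-butyl N-[3-[(E)-3-[3,4-bis(methoxymethoxy)phenyl]prop-2-enamido]propyl]-N-[4-[(E)-3-[3,4-bis(methoxymethoxy)phenyl]prop-2-enamido]butyl]carbamate
Conditions: 11 (2.5 equiv), Pd(OAc)2 (10 mol %), P(o-tol)3 (20 mol %), Et3N (5 equiv), BHT (5 mol %), DMF, 100 °C, sealed vessel, Ar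
Reagents that add atoms: none
Why: Pd(OAc)2 is reduced in the flask by the phosphine to zerovalent palladium, which inserts into the C–Br bond of 11; the resulting arylpalladium bromide coordinates a terminal C=C of 8 and adds across it in a syn carbopalladation that puts the aryl group on the unsubstituted CH2 carbon and palladium next to the carbonyl, and bond rotation followed by syn β-hydride elimination releases the conjugated alkene while Et3N takes up HBr and regenerates the catalyst. The closest known reaction type is the Mizoroki–Heck arylation of N-monosubstituted acrylamides with electron-rich aryl bromides to E-cinnamamides, here run twice on one substrate with an excess of 11. No ring closes and no stereocentre is created; the only stereochemical element is the geometry of the two new double bonds. β-Regioselectivity follows from the steric and electronic bias of the monosubstituted, acceptor-substituted alkene, and E geometry from the syn-insertion/syn-elimination sequence, in which the arrangement with aryl and carboxamide anti is strongly preferred. Chemoselectivity rests on the substrate: N4 is a carbamate and can neither add to the acrylamide nor bind palladium, the phenols are base-stable MOM ethers, and the bulky P(o-tol)3 keeps the catalyst alive at the temperature that the electron-rich bromide needs.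

**Step 6**
Reactants: 12 tert-butyl N-[3-[(E)-3-[3,4-bis(methoxymethoxy)phenyl]prop-2-enamido]propyl]-N-[4-[(E)-3-[3,4-bis(methoxymethoxy)phenyl]prop-2-enamido]butyl]carbamate
Product: 13 N1,N8-bis[(E)-3-(3,4-dihydroxyphenyl)prop-2-enoyl]spermidine (N1,N8-bis(caffeoyl)spermidine), handled as its hydrochloride
Conditions: anhydrous HCl (3 M in MeOH), 0 °C to rt, Ar; evaporation
Reagents that add atoms: none
Why: Acid-catalysed acetal exchange transfers the four methoxymethyl groups to methanol and the same acid fragments the tert-butyl carbamate (loss of 2-methylpropene and CO2), while the cinnamamide C=C and C–N bonds are stable to anhydrous HCl at room temperature, so the E geometry is retained.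

**Compound list**

1 | spermidine | NCCCCNCCCN | starting material
2 | ethyl trifluoroacetate | CCOC(=O)C(F)(F)F | starting material
3 | di-tert-butyl dicarbonate | CC(C)(C)OC(=O)OC(=O)OC(C)(C)C | starting material
4 | N1,N8-bis(trifluoroacetyl)spermidine | O=C(NCCCCNCCCNC(=O)C(F)(F)F)C(F)(F)F | intermediate
5 | tert-butyl N-[3-(trifluoroacetamido)propyl]-N-[4-(trifluoroacetamido)butyl]carbamate | CC(C)(C)OC(=O)N(CCCCNC(=O)C(F)(F)F)CCCNC(=O)C(F)(F)F | intermediate
6 | tert-butyl N-(4-aminobutyl)-N-(3-aminopropyl)carbamate (N4-Boc-spermidine) | CC(C)(C)OC(=O)N(CCCCN)CCCN | intermediate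
7 | acryloyl chloride | C=CC(=O)Cl | starting material
8 | tert-butyl N-(3-acrylamidopropyl)-N-(4-acrylamidobutyl)carbamate | C=CC(=O)NCCCCN(C(=O)OC(C)(C)C)CCCNC(=O)C=C | intermediate
9 | 4-bromocatechol (4-bromobenzene-1,2-diol) | Oc1ccc(Br)cc1O | starting material
10 | chloromethyl methyl ether | COCCl | starting material
11 | 4-bromo-1,2-bis(methoxymethoxy)benzene | COCOc1ccc(Br)cc1OCOC | intermediate
12 | tert-butyl N-[3-[(E)-3-[3,4-bis(methoxymethoxy)phenyl]prop-2-enamido]propyl]-N-[4-[(E)-3-[3,4-bis(methoxymethoxy)phenyl]prop-2-enamido]butyl]carbamate | COCOc1ccc(/C=C/C(=O)NCCCCN(C(=O)OC(C)(C)C)CCCNC(=O)/C=C/c2ccc(OCOC)c(OCOC)c2)cc1OCOC | intermediate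
13 | N1,N8-bis[(E)-3-(3,4-dihydroxyphenyl)prop-2-enoyl]spermidine (N1,N8-bis(caffeoyl)spermidine) | O=C(/C=C/c1ccc(O)c(O)c1)NCCCCNCCCNC(=O)/C=C/c1ccc(O)c(O)c1 | target

**Step count**

Total step count: 6. Longest linear sequence: 5 steps (steps 1, 2, 3, 5, 6); the aryl bromide branch (step 4) joins at step 5.

**Steps most likely to fail**

Step 5 (twofold Heck coupling). Oxidative addition into the electron-rich aryl bromide is slow, so palladium metal may precipitate before the second acrylamide terminus has been arylated, and the bis-acrylamide may polymerise thermally at 100 °C. The fallback moves the aryl–vinyl coupling to a small, single-site alkene and forms the amides afterwards. It sets out from 11, with diamine 6 as the amine partner, and comes back to the route at 12. Bromide 11 would be coupled with acrylic acid (Pd(OAc)2, P(o-tol)3, Et3N, DMF, 100 °C) to give (E)-3-[3,4-bis(methoxymethoxy)phenyl]prop-2-enoic acid F1, a reaction in which the alkene can be used in excess. Two equivalents of F1 would then be condensed with 6 (EDC·HCl, HOBt, CH2Cl2, rt) to give 12, bypassing 8.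

Step 3 (bis-acryloylation). Unreacted primary amine may add in conjugate fashion to acryloyl groups already installed, giving oligomers, and the product may polymerise by a radical pathway during concentration. The fallback keeps the alkene masked while free amine is present. It sets out from 6 and comes back at 8. Acylation of 6 with 3-chloropropanoyl chloride (Et3N, CH2Cl2, 0 °C) should give tert-butyl N-[3-(3-chloropropanamido)propyl]-N-[4-(3-chloropropanamido)butyl]carbamate F2. E1cB elimination of HCl from both arms (Et3N, MeCN, 70 °C) would then unveil the two acrylamides and deliver 8.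

Step 6 (global deprotection). Methoxymethyl or formaldehyde-derived cations may be captured by the electron-rich catechol rings or by the liberated N4 amine, and the free catechols may be oxidised by air to ortho-quinones during isolation. The fallback changes the phenol protection to a ketal that releases only acetone. It sets out from 9 and comes back at 13. Ketalisation of 9 with 2,2-dimethoxypropane (TsOH cat., toluene, reflux with removal of methanol) should give 5-bromo-2,2-dimethyl-1,3-benzodioxole F3. Heck coupling of F3 with 8 under the conditions of step 5 would give tert-butyl N-[3-[(E)-3-(2,2-dimethyl-1,3-benzodioxol-5-yl)prop-2-enamido]propyl]-N-[4-[(E)-3-(2,2-dimethyl-1,3-benzodioxol-5-yl)prop-2-enamido]butyl]carbamate F4. Treatment of F4 with TFA/H2O (9:1) at rt under argon would remove both acetonides and the Boc group and give 13 as its salt.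

**Further compounds**

F1 | step 5 | (E)-3-[3,4-bis(methoxymethoxy)phenyl]prop-2-enoic acid | COCOc1ccc(/C=C/C(=O)O)cc1OCOC
F2 | step 3 | tert-butyl N-[3-(3-chloropropanamido)propyl]-N-[4-(3-chloropropanamido)butyl]carbamate | CC(C)(C)OC(=O)N(CCCCNC(=O)CCCl)CCCNC(=O)CCCl
F3 | step 6 | 5-bromo-2,2-dimethyl-1,3-benzodioxole | CC1(C)Oc2ccc(Br)cc2O1
F4 | step 6 | tert-butyl N-[3-[(E)-3-(2,2-dimethyl-1,3-benzodioxol-5-yl)prop-2-enamido]propyl]-N-[4-[(E)-3-(2,2-dimethyl-1,3-benzodioxol-5-yl)prop-2-enamido]butyl]carbamate | CC1(C)Oc2ccc(/C=C/C(=O)NCCCCN(C(=O)OC(C)(C)C)CCCNC(=O)/C=C/c3ccc4OC(C)(C)Oc4c3)cc2O1
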